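**Plan**
1. Retrosynthesis: the two esters, the C14 aldehyde and the lactone are late adjustments. The ten-membered ring holds the 1,5-diene C10=C1–C2–C3–C4=C5, so cutting C2–C3 by a retro-[3,3] shift folds it into the six-membered ring C5–C10 with cis alkenyl groups on C5 and C10.
2. That cyclohexanol is cut at C5–C4 (alkenyl addition to a C5 ketone), at O8/O9 (epoxide of C8=C9), at C7–C11 (SN2′ opening of an oxygen bridge between C6 and C9) and at C10–C14 and C1=C2 (enolate chemistry on a bicyclic ketone).
3. Forward: 7-oxanorbornenone → quaternary C10 → bridge opening to the cyclohexene C5–C10 → five-membered O6–C12 acetal → epoxide opening → C5 ketone → cis-dialkenyl carbinol → ring expansion to the ten-membered ring → ester, lactone, acetate, C14 oxidation.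
4. Stereocentres: C6 comes from purchased (1S,4S)-1; C10 and C7 from exo alkylation and anti SN2′ opening of the bicycle; C8 and C9 from β-face epoxidation and trans-diaxial opening; the ester centre from (R)-2-methylbutanoic acid.
5. Alkene geometry: C4=C5 (ring-cis) comes from the chair transition state of the ring expansion; C1=C10 (ring-cis) from the [2,3] shift in the late SeO2 oxidation of C14.

Key step: step 15

Remark: atoms carry the germacrane numbering of the target; β is the face of ring C5–C10 that bears the C6 oxygen (the exo face of the oxanorbornene), α the opposite face.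
Remark: (1S,4S)-7-oxabicyclo[2.2.1]hept-5-en-2-one (1) is taken as a purchasable enantiopure building block.
Remark: C14 is carried as a methyl group and oxidised at the end, and the C5 oxygen of the ring-expansion precursor is β (cis to O6), because only this arrangement lets a ring lock enforce the required chair.
Remark: the acetal carbon C12 (12–18, 23–28, 30, 31) and the carbinol carbon of 3 and 4 are epimer mixtures of no consequence; their SMILES leave these centres open.

**Step 1**
Reactants: 1 (1S,4S)-7-oxabicyclo[2.2.1]hept-5-en-2-one; 2 acetaldehyde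
Product: 3 3-exo-(1-hydroxyethyl) ketone (aldol adduct at C10)
Conditions: LDA, THF, −78 °C; MeCHO, −78 °C; aqueous NH4Cl
Reagents that add atoms: none
Why: Lithium enolate aldol addition, in which the bridged enolate (C6 is a bridgehead, so C10 is the only enolisable position) is kept at −78 °C to avoid loss of the oxygen bridge and adds to acetaldehyde on the exo face, the carbinol configuration being irrelevant because it is removed in step 2.

**Step 2**
Reactants: 3 aldol adduct
Product: 5 (E)-3-ethylidene-7-oxabicyclo[2.2.1]hept-5-en-2-one, via mesylate 4 (not isolated)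
Conditions: MsCl, Et3N, CH2Cl2, 0 °C; then DBU, 0 °C → rt
Reagents that add atoms: none
Why: Mesylation followed by E1cB elimination (aldol condensation) should give the conjugated exocyclic enone, since C10 carries the only acidic hydrogen.

**Step 3**
Reactants: 5 ethylidene ketone
Product: 6 3-exo-methyl-3-endo-vinyl-7-oxabicyclo[2.2.1]hept-5-en-2-one (10β-methyl; 10α-vinyl)
Conditions: KHMDS, THF–DMPU, −78 °C; MeI, −78 → −40 °C
Reagents that add atoms: iodomethane, CI
Why: Deconjugative α-alkylation of an extended dienolate, in which γ-deprotonation of the ethylidene methyl is the only enolisation open to 5 and iodomethane attacks C10 on the exo face of the bicycle, so the new methyl (C14) is β and the vinyl group formed from the ethylidene unit (C1=C2) is α, which sets quaternary C10.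

**Step 4**
Reactants: 6 methyl vinyl ketone
Product: 7 3-exo-methyl-3-endo-vinyl-7-oxabicyclo[2.2.1]hept-5-en-2-endo-ol (5α-OH)
Conditions: NaBH4, MeOH, 0 °C
Reagents that add atoms: none
Why: Borohydride reduction is expected from the exo face to give the endo alcohol, a centre that only masks the ketone during the organometallic step and is destroyed in step 12, so either epimer would serve.

**Step 5**
Reactants: 7 bicyclic alcohol; 8 2-bromo-3,3-diethoxyprop-1-ene
Product: 11 cyclohexenediol (5α-OH; 6β-OH; 7α-(3,3-diethoxyprop-1-en-2-yl); C8=C9; 10β-methyl; 10α-vinyl), via alkenyllithium 9 (not isolated), via alkenylmagnesium bromide 10 (not isolated)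
Conditions: 8, t-BuLi, Et2O, −78 °C; MgBr2·OEt2, −78 °C; then 7, CuCl (cat.), PPh3 (cat.), Et2O–toluene, −20 → 0 °C; aqueous NH4Cl
Reagents that add atoms: none
Why: Copper-catalysed anti SN2′ ring opening of an oxabicyclic alkene by a Grignard reagent, in which the organocopper adds to C7 on the face opposite the bridge while the C9–O bond breaks, so O6 stays β, the side chain is 7α (trans) and the alkene moves to C8=C9; cleavage at C9–O is favoured because C6 is flanked by the electronegative C5 oxygen, whose magnesium alkoxide also anchors the reagent near C7.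

**Step 6**
Reactants: 11 cyclohexenediol
Product: 12 trans-fused ethyl acetal (O6–C12; 2-ethoxy-3-methylenetetrahydrofuran ring on C6–C7; 5α-OH free)
Conditions: PPTS (cat.), CH2Cl2, 4 Å molecular sieves, rt
Reagents that add atoms: none
Why: Acid-catalysed transacetalisation, in which the 6β-hydroxyl (trans-diequatorial to the side chain) closes the five-membered ring whereas the 5α-hydroxyl would need a diaxial bridged array; the acetal protects O6, keeps C12 at the aldehyde level, deactivates C11=C13 and locks the cyclohexane chair.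

**Step 7**
Reactants: 12 acetal alcohol
Product: 13 5α-O-TBS ether
Conditions: KHMDS, THF, −78 °C; TBSCl, −78 → 0 °C
Reagents that add atoms: tert-butyldimethylsilyl chloride, CC(C)(C)[Si](C)(C)Cl
Why: O-Silylation of the hindered potassium alkoxide masks O5 temporarily so that O9 will be the only free hydroxyl after step 9.

**Step 8**
Reactants: 13 silyl ether
Product: 14 8β,9β-epoxide
Conditions: mCPBA, NaHCO3, CH2Cl2, 0 °C
Reagents that add atoms: 3-chloroperbenzoic acid, O=C(OO)c1cccc(Cl)c1
Why: Prilezhaev epoxidation, for which only the cis-disubstituted ring alkene is nucleophilic enough (the vinyl group is monosubstituted and neopentylic, C11=C13 is deactivated by the allylic acetal), the peracid approaching the β face opposite the pseudo-axial 10α-vinyl group.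

**Step 9**
Reactants: 14 epoxide
Product: 15 8α-allyloxy-9β-ol
Conditions: NaH, allyl alcohol, DMF, 80 °C
Reagents that add atoms: allyl alcohol, C=CCO
Why: Alkoxide opening of the epoxide under Fürst–Plattner control, in which trans-diaxial attack is possible only at C8 (C9 is neopentylic), so O8 enters α with inversion and O9 stays β, giving the trans-diol with its two oxygens differentiated.

**Step 10**
Reactants: 15 hydroxy allyl ether
Product: 16 9β-O-PMB ether
Conditions: NaH, PMBCl, Bu4NI (cat.), DMF, 0 °C → rt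
Reagents that add atoms: 4-methoxybenzyl chloride, COc1ccc(CCl)cc1
Why: Williamson etherification of the only free hydroxyl.

**Step 11**
Reactants: 16 fully protected cyclohexane
Product: 17 5α-alcohol
Conditions: TBAF, THF, rt → 40 °C
Reagents that add atoms: none
Why: Fluoride cleavage of the only silyl ether frees the C5 hydroxyl, while the acetal and the allyl and PMB ethers are inert.

**Step 12**
Reactants: 17 alcohol
Product: 18 C5 ketone
Conditions: Dess–Martin periodinane, NaHCO3, CH2Cl2, rt
Reagents that add atoms: none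
Why: Dess–Martin oxidation of the secondary alcohol should proceed without epimerisation or β-elimination, because C6 is already in its stable trans-fused configuration and C10 is quaternary.

**Step 13**
Reactants: 19 2-bromoprop-2-en-1-ol
Product: 20 tert-butyl[(2-bromoallyl)oxy]diphenylsilane
Conditions: TBDPSCl, imidazole, CH2Cl2, 0 °C → rt
Reagents that add atoms: tert-butyl(chloro)diphenylsilane, CC(C)(C)[Si](Cl)(c1ccccc1)c1ccccc1
Why: Imidazole-promoted silylation of the primary alcohol provides the C3–C4–C15 unit as a vinyl bromide.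

**Step 14**
Reactants: 18 ketone; 20 bromoallyl silyl ether
Product: 23 cis-dialkenylcyclohexanol (5β-OH; 5α-[3-(TBDPS-oxy)prop-1-en-2-yl]; 10α-vinyl), via alkenyllithium 21 (not isolated), via alkenylcerium dichloride 22 (not isolated)
Conditions: 20, t-BuLi, Et2O, −78 °C; CeCl3, THF, −78 °C; then 18, −78 °C; aqueous NH4Cl
Reagents that add atoms: none
Why: 1,2-Addition of an alkenylcerium reagent (bromine–lithium exchange, then transmetalation) to the ketone, in which the axial trajectory of the locked chair is blocked by the syn-axial 9β-OPMB group, so the weakly basic reagent attacks equatorially from the α face and places the alkenyl group α (cis to the vinyl group) and the hydroxyl β-axial.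

**Step 15**
Reactants: 23 cis-dialkenylcyclohexanol
Product: 26 ten-membered C5 enol triflate (C4=C5 ring-cis; C1=C10 ring-trans), via potassium alkoxide 24 (not isolated), via potassium enolate 25 (not isolated)
Conditions: KHMDS, 18-crown-6, THF, −78 → 0 °C; then PhNTf2, −78 °C
Reagents that add atoms: N-phenylbis(trifluoromethanesulfonimide), O=S(=O)(N(c1ccccc1)S(=O)(=O)C(F)(F)F)C(F)(F)F
Why: Deprotonation gives the C5 potassium alkoxide 24, whose weakened C5–C10 bond lets the 3-oxido-1,5-diene C3=C4–C5–C10–C1=C2 undergo the [3,3] shift that forms C2–C3 and breaks C5–C10, and the regiodefined C4=C5 enolate 25 is then sulfonylated on oxygen by the triflimide. The reaction type is the anionic oxy-Cope ring expansion of cis-1,2-dialkenylcyclohexanols to cyclodec-5-enones with triflation of the enolate. The ten-membered ring is closed not by a cyclisation but by four-atom expansion of the cyclohexane through a chair-like six-centre transition state. No stereocentre is created, and C6–C9 pass through unchanged. The step needs the chair in which the oxyanion is pseudo-equatorial and C6 pseudo-axial (giving C4=C5 ring-cis and C1=C10 ring-trans), and this is the only chair open to 23, because the trans-fused O6–C12 acetal holds O6 and C11 equatorial and so fixes the C10 vinyl group axial, the C5 alkenyl group equatorial and the C5 oxygen axial. The warm-up is kept short and the triflimide is added cold so that sulfonylation outruns loss of silanolate from C15 of enolate 25.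

**Step 16**
Reactants: 26 enol triflate
Product: 27 C4=C5 (C5–H) diene
Conditions: Pd(OAc)2 (cat.), PPh3, HCO2H, Bu3N, DMF, 60 °C
Reagents that add atoms: none
Why: Palladium-catalysed formate reduction of the enol triflate (oxidative addition, formate exchange, decarboxylation, reductive elimination) should replace OTf by H with retention of the ring-cis C4=C5 geometry.

**Step 17**
Reactants: 27 diene
Product: 28 C8 alcohol
Conditions: Pd(PPh3)4 (cat.), sodium 4-methylbenzenesulfinate, THF–MeOH, rt
Reagents that add atoms: none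
Why: Palladium-catalysed deallylation (π-allyl formation from the unhindered O-allyl group and capture by sulfinate) frees O8 while the acetal still blocks O6 and C12.

**Step 18**
Reactants: 28 C8 alcohol; 29 (R)-2-methylbutanoic acid
Product: 30 C8 (R)-2-methylbutanoate
Conditions: DIC, DMAP (cat.), CH2Cl2, 0 °C → rt
Reagents that add atoms: none
Why: Steglich esterification installs the O8 ester, whose stereocentre comes from the acid and should not epimerise under mild carbodiimide activation.

**Step 19**
Reactants: 30 ester acetal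
Product: 31 lactol (C12 hemiacetal to O6)
Conditions: AcOH–THF–H2O (3:1:1), rt
Reagents that add atoms: water, O
Why: Mild acid hydrolysis of the 2-alkoxytetrahydrofuran acetal gives the lactol, and because O8 is already acylated only O6 can hold C12.

**Step 20**
Reactants: 31 lactol
Product: 32 α-methylene-γ-butyrolactone (6,12-olide)
Conditions: TEMPO (cat.), PhI(OAc)2, CH2Cl2, rt
Reagents that add atoms: none
Why: Oxoammonium-mediated oxidation of the lactol gives the lactone, trans-fused as fixed at C6 and C7 since step 5.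

**Step 21**
Reactants: 32 lactone
Product: 33 C9 alcohol
Conditions: DDQ, CH2Cl2–pH 7 buffer, 0 °C
Reagents that add atoms: none
Why: Oxidative cleavage of the PMB ether by DDQ (benzylic hydride abstraction, then hydrolysis) frees O9 under buffered conditions that spare the silyl ether, the esters and the diene.

**Step 22**
Reactants: 33 C9 alcohol
Product: 34 C9 acetate
Conditions: Ac2O, pyridine, DMAP (cat.), CH2Cl2, 0 °C → rt
Reagents that add atoms: acetic anhydride, CC(=O)OC(C)=O
Why: DMAP-catalysed acetylation of the only free hydroxyl.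

**Step 23**
Reactants: 34 diester
Product: 35 C14 allylic alcohol (C1=C10 ring-cis)
Conditions: SeO2 (cat.), t-BuOOH, CH2Cl2, rt
Reagents that add atoms: tert-butyl hydroperoxide, CC(C)(C)OO
Why: Allylic oxidation by SeO2 (ene reaction at C1=C10, then [2,3]-sigmatropic shift of the allylic seleninic acid) oxidises C14, and the [2,3] shift re-forms C1=C10 with the CH2OH group trans to C2, turning the ring-trans alkene into the ring-cis one as is known for germacranolides that carry a C14 methyl on a ring-trans C1=C10 bond.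

**Step 24**
Reactants: 35 C14 alcohol
Product: 36 C14 aldehyde (15-O-TBDPS)
Conditions: MnO2, CH2Cl2, rt
Reagents that add atoms: none
Why: MnO2 oxidises the primary allylic alcohol to the enal, whose geometry (CHO trans to C2) is the stable one.

**Step 25**
Reactants: 36 silyl ether
Product: 37 CNP0247637.4
Conditions: HF·pyridine, pyridine, THF, 0 °C → rt
Reagents that add atoms: none
Why: Fluoride cleavage of the TBDPS ether under non-basic conditions frees the C15 hydroxyl without acyl migration.

**Compound list**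
1 | (1S,4S)-7-oxabicyclo[2.2.1]hept-5-en-2-one | O=C1[C@@H]2C=C[C@@H](O2)C1 | starting material
2 | acetaldehyde | CC=O | starting material
3 | 3-exo-(1-hydroxyethyl)-7-oxabicyclo[2.2.1]hept-5-en-2-one (carbinol epimers) | O=C1[C@@H]2C=C[C@@H](O2)[C@H]1C(C)O | intermediate
4 | methanesulfonate of 3 | O=C1[C@@H]2C=C[C@@H](O2)[C@H]1C(C)OS(C)(=O)=O | intermediate (not isolated)
5 | (E)-3-ethylidene-7-oxabicyclo[2.2.1]hept-5-en-2-one | O=C1[C@@H]2C=C[C@@H](O2)/C1=C\C | intermediate
6 | 3-exo-methyl-3-endo-vinyl-7-oxabicyclo[2.2.1]hept-5-en-2-one | O=C1[C@@H]2C=C[C@@H](O2)[C@]1(C)C=C | intermediate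
7 | 3-exo-methyl-3-endo-vinyl-7-oxabicyclo[2.2.1]hept-5-en-2-endo-ol | O[C@@H]1[C@@H]2C=C[C@@H](O2)[C@]1(C)C=C | intermediate
8 | 2-bromo-3,3-diethoxyprop-1-ene | C=C(Br)C(OCC)OCC | starting material
9 | (3,3-diethoxyprop-1-en-2-yl)lithium | [Li]C(=C)C(OCC)OCC | intermediate (not isolated)
10 | (3,3-diethoxyprop-1-en-2-yl)magnesium bromide | Br[Mg]C(=C)C(OCC)OCC | intermediate (not isolated)
11 | 3-(3,3-diethoxyprop-1-en-2-yl)-6-methyl-6-vinylcyclohex-4-ene-1,2-diol (5α-OH, 6β-OH, 7α side chain, 10β-Me, 10α-vinyl) | O[C@@H]1[C@@H](O)[C@H](C(=C)C(OCC)OCC)C=C[C@]1(C)C=C | intermediate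
12 | 2-ethoxy-6-methyl-3-methylene-6-vinyl-2,3,3a,6,7,7a-hexahydrobenzofuran-7-ol (trans-fused O6–C12 acetal, 5α-OH) | O[C@@H]1[C@H]2OC(OCC)C(=C)[C@@H]2C=C[C@]1(C)C=C | intermediate
13 | 5α-O-TBS ether of 12 | CC(C)(C)[Si](C)(C)O[C@@H]1[C@H]2OC(OCC)C(=C)[C@@H]2C=C[C@]1(C)C=C | intermediate
14 | 8β,9β-epoxide of 13 | CC(C)(C)[Si](C)(C)O[C@@H]1[C@H]2OC(OCC)C(=C)[C@@H]2[C@H]3O[C@H]3[C@]1(C)C=C | intermediate
15 | 8α-allyloxy-9β-hydroxy compound (5α-OTBS) | CC(C)(C)[Si](C)(C)O[C@@H]1[C@H]2OC(OCC)C(=C)[C@@H]2[C@H](OCC=C)[C@@H](O)[C@]1(C)C=C | intermediate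
16 | 8α-allyloxy-9β-(4-methoxybenzyloxy) compound (5α-OTBS) | CC(C)(C)[Si](C)(C)O[C@@H]1[C@H]2OC(OCC)C(=C)[C@@H]2[C@H](OCC=C)[C@@H](OCc3ccc(OC)cc3)[C@]1(C)C=C | intermediate
17 | 5α-alcohol (8α-O-allyl, 9β-O-PMB, O6–C12 acetal) | O[C@@H]1[C@H]2OC(OCC)C(=C)[C@@H]2[C@H](OCC=C)[C@@H](OCc3ccc(OC)cc3)[C@]1(C)C=C | intermediate
18 | C5 ketone (8α-O-allyl, 9β-O-PMB, 10β-Me, 10α-vinyl, O6–C12 acetal) | O=C1[C@H]2OC(OCC)C(=C)[C@@H]2[C@H](OCC=C)[C@@H](OCc3ccc(OC)cc3)[C@]1(C)C=C | intermediate
19 | 2-bromoprop-2-en-1-ol | C=C(Br)CO | starting material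
20 | tert-butyl[(2-bromoallyl)oxy]diphenylsilane | C=C(Br)CO[Si](c1ccccc1)(c1ccccc1)C(C)(C)C | intermediate
21 | [3-(tert-butyldiphenylsilyloxy)prop-1-en-2-yl]lithium | [Li]C(=C)CO[Si](c1ccccc1)(c1ccccc1)C(C)(C)C | intermediate (not isolated)
22 | [3-(tert-butyldiphenylsilyloxy)prop-1-en-2-yl]cerium dichloride | Cl[Ce](Cl)C(=C)CO[Si](c1ccccc1)(c1ccccc1)C(C)(C)C | intermediate (not isolated)
23 | cis-1,2-dialkenylcyclohexanol (5β-OH, 5α-[3-(TBDPS-oxy)prop-1-en-2-yl], O6–C12 ethyl acetal trans-fused at C6/C7, 8α-O-allyl, 9β-O-PMB, 10β-Me, 10α-vinyl) | C=C(CO[Si](c1ccccc1)(c1ccccc1)C(C)(C)C)[C@]1(O)[C@H]2OC(OCC)C(=C)[C@@H]2[C@H](OCC=C)[C@@H](OCc3ccc(OC)cc3)[C@]1(C)C=C | intermediate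
24 | potassium alkoxide of 23 | C=C(CO[Si](c1ccccc1)(c1ccccc1)C(C)(C)C)[C@]1([O-])[C@H]2OC(OCC)C(=C)[C@@H]2[C@H](OCC=C)[C@@H](OCc3ccc(OC)cc3)[C@]1(C)C=C.[K+] | intermediate (not isolated)
25 | potassium C4=C5 enolate of the ten-membered ring (C3 cis to C6, C1=C10 ring-trans) | C=C1C(OCC)O[C@@H]2/C([O-])=C(/CO[Si](c3ccccc3)(c3ccccc3)C(C)(C)C)CC/C=C(\C)[C@H](OCc3ccc(OC)cc3)[C@@H](OCC=C)[C@@H]12.[K+] | intermediate (not isolated)
26 | ten-membered C5 enol triflate (C4=C5 ring-cis, C1=C10 ring-trans with C14 methyl, 15-O-TBDPS, O6–C12 ethyl acetal, 8-O-allyl, 9-O-PMB) | C=C1C(OCC)O[C@@H]2/C(OS(=O)(=O)C(F)(F)F)=C(/CO[Si](c3ccccc3)(c3ccccc3)C(C)(C)C)CC/C=C(\C)[C@H](OCc3ccc(OC)cc3)[C@@H](OCC=C)[C@@H]12 | intermediate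
27 | C5–H diene (triflate of 26 replaced by H) | C=C1C(OCC)O[C@@H]2/C=C(/CO[Si](c3ccccc3)(c3ccccc3)C(C)(C)C)CC/C=C(\C)[C@H](OCc3ccc(OC)cc3)[C@@H](OCC=C)[C@@H]12 | intermediate
28 | C8 alcohol | C=C1C(OCC)O[C@@H]2/C=C(/CO[Si](c3ccccc3)(c3ccccc3)C(C)(C)C)CC/C=C(\C)[C@H](OCc3ccc(OC)cc3)[C@@H](O)[C@@H]12 | intermediate
29 | (R)-2-methylbutanoic acid | CC[C@@H](C)C(=O)O | starting material
30 | C8 (R)-2-methylbutanoate (O6–C12 ethyl acetal) | C=C1C(OCC)O[C@@H]2/C=C(/CO[Si](c3ccccc3)(c3ccccc3)C(C)(C)C)CC/C=C(\C)[C@H](OCc3ccc(OC)cc3)[C@@H](OC(=O)[C@H](C)CC)[C@@H]12 | intermediate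
31 | lactol (C12 hemiacetal to O6) | C=C1C(O)O[C@@H]2/C=C(/CO[Si](c3ccccc3)(c3ccccc3)C(C)(C)C)CC/C=C(\C)[C@H](OCc3ccc(OC)cc3)[C@@H](OC(=O)[C@H](C)CC)[C@@H]12 | intermediate
32 | α-methylene-γ-butyrolactone (9-O-PMB, 15-O-TBDPS, C14 methyl) | C=C1C(=O)O[C@@H]2/C=C(/CO[Si](c3ccccc3)(c3ccccc3)C(C)(C)C)CC/C=C(\C)[C@H](OCc3ccc(OC)cc3)[C@@H](OC(=O)[C@H](C)CC)[C@@H]12 | intermediate
33 | C9 alcohol | C=C1C(=O)O[C@@H]2/C=C(/CO[Si](c3ccccc3)(c3ccccc3)C(C)(C)C)CC/C=C(\C)[C@H](O)[C@@H](OC(=O)[C@H](C)CC)[C@@H]12 | intermediate
34 | C9 acetate (C1=C10 ring-trans, C14 methyl) | C=C1C(=O)O[C@@H]2/C=C(/CO[Si](c3ccccc3)(c3ccccc3)C(C)(C)C)CC/C=C(\C)[C@H](OC(C)=O)[C@@H](OC(=O)[C@H](C)CC)[C@@H]12 | intermediate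
35 | C14 alcohol (C1=C10 ring-cis) | C=C1C(=O)O[C@@H]2/C=C(/CO[Si](c3ccccc3)(c3ccccc3)C(C)(C)C)CC/C=C(/CO)[C@H](OC(C)=O)[C@@H](OC(=O)[C@H](C)CC)[C@@H]12 | intermediate
36 | C14 aldehyde, 15-O-TBDPS ether of the target | C=C1C(=O)O[C@@H]2/C=C(/CO[Si](c3ccccc3)(c3ccccc3)C(C)(C)C)CC/C=C(/C=O)[C@H](OC(C)=O)[C@@H](OC(=O)[C@H](C)CC)[C@@H]12 | intermediate
37 | CNP0247637.4 | C=C1C(=O)O[C@@H]2/C=C(/CO)CC/C=C(/C=O)[C@H](OC(C)=O)[C@@H](OC(=O)[C@H](C)CC)[C@@H]12 | target

**Step count**
Total: 25 steps. Longest linear sequence: 24 steps (steps 1–12 and 14–25, from 1 to 37); step 13 makes the side-chain reagent 20.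

**Steps most likely to fail**

1. Step 15 (key step). The process at risk is loss of tert-butyldiphenylsilanolate from C15 of the potassium enolate (β-elimination) before it is sulfonylated, or unselective base-induced cleavage during the warm-up. The fallback sets out from 23 and avoids the free enolate at ambient temperature. Thermal oxy-Cope rearrangement of 23 without base (o-dichlorobenzene, about 200 °C) runs through the same locked chair and, after tautomerisation of the enol, should give the ten-membered C5 ketone F1. KHMDS is then added at −78 °C to a solution of ketone F1 and N-phenyltriflimide (internal quench), so the C4 enolate is sulfonylated as it forms. Deprotonation is expected at C4 because the C6 hydrogen is flanked by oxygen. The route is rejoined at 26.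

2. Step 5. The processes at risk are decomposition of the β-alkoxy alkenylmagnesium reagent before transfer, delivery to C8 instead of C7, and syn instead of anti opening. The fallback sets out from 7 and changes both the nucleophile and the way it is made. Nickel-catalysed Markovnikov hydroalumination of commercial 3,3-diethoxyprop-1-yne with DIBAL-H (NiCl2(dppp) cat.) gives diisobutyl(3,3-diethoxyprop-1-en-2-yl)alane F2. Alcohol 7 is converted into its aluminium alkoxide with DIBAL-H and then treated with alane F2 under CuCl/N-heterocyclic carbene catalysis. The Lewis-acidic aluminium activates the bridge oxygen, and anti SN2′ transfer of the alkenyl group to C7 should give 11, where the route is rejoined.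

3. Step 9. The processes at risk are slow opening at the hindered C8 (a syn-axial vinyl group flanks the trajectory) and cleavage or migration of the silyl ether under hot alkoxide. The fallback sets out from 14 and installs O8 with a non-basic carboxylate, then exchanges protecting groups. Cesium acetate with 18-crown-6 in DMF should open the epoxide at C8 to the 8α-acetoxy-9β-ol F3. 4-Methoxybenzyl trichloroacetimidate with catalytic PPTS gives the 9β-O-PMB acetate F4. K2CO3 in MeOH gives the 8α-alcohol F5. NaH and allyl bromide then give 16, where the route is rejoined.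

**Further compounds**
F1 | step 15 | ten-membered C5 ketone (C4 epimers; C1=C10 ring-trans; 15-O-TBDPS; O6–C12 ethyl acetal; 8-O-allyl; 9-O-PMB) | C=C1C(OCC)O[C@@H]2C(=O)C(CO[Si](c3ccccc3)(c3ccccc3)C(C)(C)C)CC/C=C(\C)[C@H](OCc3ccc(OC)cc3)[C@@H](OCC=C)[C@@H]12
F2 | step 5 | diisobutyl(3,3-diethoxyprop-1-en-2-yl)alane | CC(C)C[Al](CC(C)C)C(=C)C(OCC)OCC
F3 | step 9 | 8α-acetoxy-9β-ol (5α-OTBS; O6–C12 acetal) | CC(C)(C)[Si](C)(C)O[C@@H]1[C@H]2OC(OCC)C(=C)[C@@H]2[C@H](OC(C)=O)[C@@H](O)[C@]1(C)C=C
F4 | step 9 | 8α-acetoxy-9β-(4-methoxybenzyloxy) compound | CC(C)(C)[Si](C)(C)O[C@@H]1[C@H]2OC(OCC)C(=C)[C@@H]2[C@H](OC(C)=O)[C@@H](OCc3ccc(OC)cc3)[C@]1(C)C=C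
F5 | step 9 | 8α-hydroxy-9β-(4-methoxybenzyloxy) compound | CC(C)(C)[Si](C)(C)O[C@@H]1[C@H]2OC(OCC)C(=C)[C@@H]2[C@H](O)[C@@H](OCc3ccc(OC)cc3)[C@]1(C)C=C
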